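**Plan** (locants: ring O1, C2(=O), C3, C4(OH), C5, C6; side chain C1'–C15' on C6)

1. Retrosynthetic cuts: the ring is first taken back to the aromatic 4-hydroxy-2-pyrone (C5=C6 restored). Then the C1'–C2' bond (exocyclic CH2 on ring C6 to the first carbinol) is cut, giving triacetic acid lactone and a C14 aldehyde. The aldehyde goes back through a Claisen cut (its C2–C3 bond) to a C12 β-keto ester and tert-butyl acetate.
2. Forward order: the C14 syn-diol chain is built (steps 1–5), joined to the intact, flat pyrone ring through its 6-methyl carbon (step 6) and desilylated (step 7). The ring is dearomatized last by hydrogenation (step 8); the ring is never closed, it is bought.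
3. Enabling feature: the ring of the target (O1, C2–C6) is the 5,6-dihydro form of a 4-hydroxy-2-pyrone and carries its chain on an exocyclic CH2 at C6. In the aromatic pyrone this CH2 is the vinylogous methyl group, so the whole six-carbon ring unit can act as the nucleophile without protection, and the new carbinol C2' lies β to the oxygen-bearing C4' of the aldehyde.
4. Stereochemistry: C6' by catalytic asymmetric hydrogenation (step 1); C4' relayed from C6' by 1,3-syn reduction (step 3); C2' relayed from C4' by 1,3-anti induction in the coupling (step 6); ring C6 by catalyst-controlled hydrogenation of the pyrone (step 8).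

Key step: step 6

Assumption: the MeO-BIPHEP enantiomer that leads to the (6R)-dihydropyranone in step 8 can be assigned by a test reaction. The sense is to be checked on compound 11 itself, which should give the (R)-6-methyl dihydropyranone with that enantiomer.
Remark: the descriptor at C4' reads R in the silylated compounds 13 and 14 and S in 15 and 16 through CIP ranking only; no centre is inverted.

**Step 1**
Reactants: 1 methyl 3-oxododecanoate
Product: 2 methyl (3S)-3-hydroxydodecanoate
Conditions: H2 (50 bar), [RuCl2((S)-BINAP)] (0.1 mol %), MeOH, 50 °C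
Reagents that add atoms: none
Why: Noyori asymmetric hydrogenation of a β-keto ester, in which the keto ester chelates Ru and the (S)-BINAP ligand should direct hydride to the face that gives the (3S)-alcohol, the sense known for simple alkyl β-keto esters.

**Step 2**
Reactants: 2 methyl (3S)-3-hydroxydodecanoate; 3 tert-butyl acetate
Product: 5 tert-butyl (5S)-5-hydroxy-3-oxotetradecanoate, via lithium enolate of tert-butyl acetate 4 (not isolated)
Conditions: 3 (4 equiv), LDA (4 equiv), THF, −78 °C; then 2, −78 → −20 °C; aq. NH4Cl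
Reagents that add atoms: none
Why: Crossed Claisen condensation of an unprotected β-hydroxy ester with excess ester enolate, in which the first equivalent forms the alkoxide, the next adds to the methyl ester, and the product rests as its β-keto ester enolate so that no second addition occurs and C5 is not touched.

**Step 3**
Reactants: 5 tert-butyl (5S)-5-hydroxy-3-oxotetradecanoate
Product: 7 tert-butyl (3S,5S)-3,5-dihydroxytetradecanoate, via diethylboron chelate 6 (not isolated)
Conditions: Et2BOMe (1.1 equiv), THF/MeOH 4:1, −78 °C; NaBH4 (1.2 equiv); AcOH; MeOH co-evaporation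
Reagents that add atoms: none
Why: Narasaka–Prasad reduction, in which the diethylboron chelate 6 holds hydroxyl and ketone in a six-membered half-chair and external hydride adds axially, which should give the 1,3-syn diol so that C3 is relayed from C5.

**Step 4**
Reactants: 7 tert-butyl (3S,5S)-3,5-dihydroxytetradecanoate
Product: 8 tert-butyl (3S,5S)-3,5-bis(tert-butyldimethylsilyloxy)tetradecanoate
Conditions: TBSCl (3 equiv), imidazole (6 equiv), DMAP (cat.), DMF, 40 °C
Reagents that add atoms: tert-butyldimethylsilyl chloride, CC(C)(C)[Si](C)(C)Cl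
Why: Standard silylation of both secondary alcohols, chosen because silyl ethers are non-chelating β-substituents (needed for the polar 1,3-anti model in step 6) and should survive DIBAL-H and BF3 at −78 °C.

**Step 5**
Reactants: 8 tert-butyl (3S,5S)-3,5-bis(tert-butyldimethylsilyloxy)tetradecanoate
Product: 10 (3S,5S)-3,5-bis(tert-butyldimethylsilyloxy)tetradecanal, via aluminium hemiacetal 9 (not isolated)
Conditions: DIBAL-H (1.2 equiv), toluene, −78 °C; MeOH at −78 °C; aq. Rochelle salt
Reagents that add atoms: none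
Why: Partial reduction of an ester with DIBAL-H, in which the tetrahedral aluminium hemiacetal 9 should be stable at −78 °C and release the aldehyde only on work-up, leaving the silyl ethers and both stereocentres untouched.

**Step 6**
Reactants: 10 (3S,5S)-3,5-bis(tert-butyldimethylsilyloxy)tetradecanal; 11 4-hydroxy-6-methyl-2H-pyran-2-one (triacetic acid lactone)
Product: 14 6-[(2R,4R,6S)-4,6-bis(tert-butyldimethylsilyloxy)-2-hydroxypentadecyl]-4-hydroxy-2H-pyran-2-one, via 2,4-bis(trimethylsilyloxy)-6-methylene-6H-pyran 12 (not isolated), via 4-O-trimethylsilyl adduct 13 (not isolated)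
Conditions: 11 (1.6 equiv), LDA (3.4 equiv), THF, −78 °C; TMSCl (3.6 equiv), −78 → 0 °C; solvent exchange to CH2Cl2 under Ar; 10 (1 equiv), BF3·OEt2 (1.2 equiv), CH2Cl2, −78 °C; aq. NaHCO3; then citric acid, MeOH/H2O, 0 °C
Reagents that add atoms: none
Why: Proposed new method: double deprotonation of 11 (O–H, then the 6-methyl group) followed by O,O-silylation should give the cross-conjugated silyl trienol ether 12, whose exocyclic CH2 adds to the BF3-bound aldehyde through an open transition state while the ring re-aromatizes to the 2-pyrone and the 2-O-silyl group is lost (13, then 14 after mild acid); the closest known reaction types are the vinylogous Mukaiyama aldol of the silyl dienol ether of 2,2,6-trimethyl-1,3-dioxin-4-one, which also attacks through an exocyclic methylene, and the terminal aldol addition of the acyclic 1,3,5-tris(silyloxy)hexatriene derived from a 3,5-dioxo ester, of which 12 is the ring-closed form. No ring is closed in this step, because the six-membered lactone ring (O1, C2–C6) enters intact and flat. The one new stereocentre, C2' of the side chain, should be controlled by the silyloxy-bearing β-carbon of 10 (the later C4'): with monodentate BF3 no chelate is possible, the aldehyde reacts through the conformer in which the Cβ–O and C=O dipoles are opposed, and the nucleophile comes in on the side away from the Cβ alkyl chain, which is the polar 1,3-anti model and gives the 2',4'-anti relation of the target. The step needs ε-regioselectivity (exocyclic CH2, not ring C3 or C5), which is secured because only attack through the exocyclic terminus restores the aromatic pyrone and because that terminus is the least hindered end of the trienol ether. It also needs the silyl ethers of 10 to survive the Lewis acid, which the TBS groups at −78 °C should do.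

**Step 7**
Reactants: 14 6-[(2R,4R,6S)-4,6-bis(tert-butyldimethylsilyloxy)-2-hydroxypentadecyl]-4-hydroxy-2H-pyran-2-one
Product: 15 4-hydroxy-6-[(2R,4S,6S)-2,4,6-trihydroxypentadecyl]-2H-pyran-2-one
Conditions: HF (48 % aq.), MeCN, 0 °C → rt
Reagents that add atoms: none
Why: Acidic fluoride desilylation driven by Si–F bond formation, to which the aromatic 4-hydroxy-2-pyrone and the secondary carbinols should be inert, so that no stereocentre is touched.

**Step 8**
Reactants: 15 4-hydroxy-6-[(2R,4S,6S)-2,4,6-trihydroxypentadecyl]-2H-pyran-2-one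
Product: 16 (6R)-4-hydroxy-6-[(2R,4S,6S)-2,4,6-trihydroxypentadecyl]-5,6-dihydro-2H-pyran-2-one
Conditions: H2 (60 bar), [Ru(OAc)2(MeO-BIPHEP)] (1 mol %; ligand enantiomer chosen for R at ring C6), HBF4·OEt2 (2 mol %), MeOH, 60 °C; extraction into aq. NaHCO3, acidification
Reagents that add atoms: none
Why: Catalytic asymmetric hydrogenation of the 5,6-double bond of 6-alkyl-4-hydroxy-2-pyrones with cationic Ru(II)–atropisomeric diphosphine complexes is a known dearomatizing reduction, so the chiral catalyst is expected to choose the ring face and set C6 as R, while the 3,4-double bond (the enol of the β-keto lactone) and the side-chain carbinols should stay untouched.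

**Compound list**

1 | methyl 3-oxododecanoate | CCCCCCCCCC(=O)CC(=O)OC | starting material
2 | methyl (3S)-3-hydroxydodecanoate | CCCCCCCCC[C@H](O)CC(=O)OC | intermediate
3 | tert-butyl acetate | CC(=O)OC(C)(C)C | starting material
4 | lithium enolate of tert-butyl acetate (not isolated) | [Li+].[O-]C(=C)OC(C)(C)C | intermediate
5 | tert-butyl (5S)-5-hydroxy-3-oxotetradecanoate | CCCCCCCCC[C@H](O)CC(=O)CC(=O)OC(C)(C)C | intermediate
6 | diethylboron chelate, tert-butyl (5S)-5-(diethylboranyloxy)-3-oxotetradecanoate (not isolated) | CCCCCCCCC[C@H](OB(CC)CC)CC(=O)CC(=O)OC(C)(C)C | intermediate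
7 | tert-butyl (3S,5S)-3,5-dihydroxytetradecanoate | CCCCCCCCC[C@H](O)C[C@H](O)CC(=O)OC(C)(C)C | intermediate
8 | tert-butyl (3S,5S)-3,5-bis(tert-butyldimethylsilyloxy)tetradecanoate | CCCCCCCCC[C@H](O[Si](C)(C)C(C)(C)C)C[C@H](O[Si](C)(C)C(C)(C)C)CC(=O)OC(C)(C)C | intermediate
9 | aluminium hemiacetal, (3S,5S)-1-tert-butoxy-1-(diisobutylalumanyloxy)-3,5-bis(tert-butyldimethylsilyloxy)tetradecane (not isolated) | CCCCCCCCC[C@H](O[Si](C)(C)C(C)(C)C)C[C@H](O[Si](C)(C)C(C)(C)C)CC(O[Al](CC(C)C)CC(C)C)OC(C)(C)C | intermediate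
10 | (3S,5S)-3,5-bis(tert-butyldimethylsilyloxy)tetradecanal | CCCCCCCCC[C@H](O[Si](C)(C)C(C)(C)C)C[C@H](O[Si](C)(C)C(C)(C)C)CC=O | intermediate
11 | 4-hydroxy-6-methyl-2H-pyran-2-one (triacetic acid lactone) | CC1=CC(O)=CC(=O)O1 | starting material
12 | 2,4-bis(trimethylsilyloxy)-6-methylene-6H-pyran (not isolated) | C=C1C=C(O[Si](C)(C)C)C=C(O[Si](C)(C)C)O1 | intermediate
13 | 6-[(2R,4R,6S)-4,6-bis(tert-butyldimethylsilyloxy)-2-hydroxypentadecyl]-4-(trimethylsilyloxy)-2H-pyran-2-one (not isolated) | CCCCCCCCC[C@H](O[Si](C)(C)C(C)(C)C)C[C@H](O[Si](C)(C)C(C)(C)C)C[C@@H](O)CC1=CC(O[Si](C)(C)C)=CC(=O)O1 | intermediate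
14 | 6-[(2R,4R,6S)-4,6-bis(tert-butyldimethylsilyloxy)-2-hydroxypentadecyl]-4-hydroxy-2H-pyran-2-one | CCCCCCCCC[C@H](O[Si](C)(C)C(C)(C)C)C[C@H](O[Si](C)(C)C(C)(C)C)C[C@@H](O)CC1=CC(O)=CC(=O)O1 | intermediate
15 | 4-hydroxy-6-[(2R,4S,6S)-2,4,6-trihydroxypentadecyl]-2H-pyran-2-one | CCCCCCCCC[C@H](O)C[C@H](O)C[C@@H](O)CC1=CC(O)=CC(=O)O1 | intermediate
16 | (6R)-4-hydroxy-6-[(2R,4S,6S)-2,4,6-trihydroxypentadecyl]-5,6-dihydro-2H-pyran-2-one | CCCCCCCCC[C@H](O)C[C@H](O)C[C@@H](O)C[C@@H]1CC(O)=CC(=O)O1 | target

**Step count**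

Total steps: 8. Longest linear sequence: 8 (1 → 16); compounds 3 and 11 enter as bought materials.

**Steps most likely to fail**

1. Step 6 (proposed new method). The trienol ether may be silylated on carbon instead of oxygen, or be protonated back to 11 before it meets the aldehyde. Attack may occur through a ring carbon instead of the exocyclic terminus, or facial discrimination at the aldehyde may be weak. The fallback uses known chemistry, sets out from 10 and comes back at 15: the side-chain bond is made by an established Mukaiyama aldol and the pyrone ring is then built around it. Aldehyde 10 is treated with 1-(tert-butyldimethylsilyloxy)-1-methoxyethene and BF3·OEt2 (CH2Cl2, −78 °C), which should give, by the same polar 1,3-anti induction, methyl (3R,5R,7S)-5,7-bis(tert-butyldimethylsilyloxy)-3-hydroxyhexadecanoate F1. Silylation (TBSOTf, 2,6-lutidine, CH2Cl2) gives methyl (3R,5S,7S)-3,5,7-tris(tert-butyldimethylsilyloxy)hexadecanoate F2. The dianion of methyl acetoacetate (NaH, then n-BuLi, THF, 0 °C) is acylated at its terminal carbon by the ester to give methyl (7R,9S,11S)-7,9,11-tris(tert-butyldimethylsilyloxy)-3,5-dioxoicosanoate F3. DBU in toluene (80 °C) closes the enol lactone to 4-hydroxy-6-[(2R,4S,6S)-2,4,6-tris(tert-butyldimethylsilyloxy)pentadecyl]-2H-pyran-2-one F4, and aqueous HF in MeCN as in step 7 returns the route to 15.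

2. Step 8. Facial selection at ring C6 may be poor if the free 2'-hydroxyl binds the metal and opposes the ligand's preference. The triol may slow the catalyst, the 3,4-enol may be reduced further, or water may be lost from C2' under the acidic conditions. The fallback sets out from 10 and comes back at 16: ring C6 is set by substrate-controlled reduction of an open-chain ketone and the ring is closed by lactonization. Aldehyde 10 and 1-methoxy-1,3-bis(trimethylsilyloxy)buta-1,3-diene with BF3·OEt2 (CH2Cl2, −78 °C) should give methyl (5R,7R,9S)-7,9-bis(tert-butyldimethylsilyloxy)-5-hydroxy-3-oxooctadecanoate F5. Narasaka–Prasad reduction (Et2BOMe, NaBH4, THF/MeOH, −78 °C) gives the 1,3-syn diol methyl (3R,5S,7R,9S)-7,9-bis(tert-butyldimethylsilyloxy)-3,5-dihydroxyoctadecanoate F6. 2,2-Dimethoxypropane with PPTS gives methyl 2-[(4R,6S)-6-[(2R,4S)-2,4-bis(tert-butyldimethylsilyloxy)tridecyl]-2,2-dimethyl-1,3-dioxan-4-yl]acetate F7. Claisen condensation with excess lithium enolate of tert-butyl acetate (THF, −78 → −30 °C) gives tert-butyl 4-[(4R,6S)-6-[(2R,4S)-2,4-bis(tert-butyldimethylsilyloxy)tridecyl]-2,2-dimethyl-1,3-dioxan-4-yl]-3-oxobutanoate F8. Aqueous HF in MeCN removes the silyl ethers and the acetonide to give tert-butyl (5R,7R,9S,11S)-5,7,9,11-tetrahydroxy-3-oxoicosanoate F9, and TFA in CH2Cl2 cleaves the ester and lactonizes onto the C5 hydroxyl to give 16.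

3. Step 5. The hindered tert-butyl ester may stall, or the reduction may run on to the primary alcohol; silanol may also be eliminated from the β-silyloxy aldehyde during work-up. The fallback sets out from 8 and comes back at 10 by a reduction–oxidation detour: LiAlH4 (Et2O, 0 °C) reduces the ester fully to (3R,5S)-3,5-bis(tert-butyldimethylsilyloxy)tetradecan-1-ol F10, and Dess–Martin periodinane (CH2Cl2, NaHCO3) oxidizes it to 10.

**Further compounds**

F1 | step 6 | methyl (3R,5R,7S)-5,7-bis(tert-butyldimethylsilyloxy)-3-hydroxyhexadecanoate | CCCCCCCCC[C@H](O[Si](C)(C)C(C)(C)C)C[C@H](O[Si](C)(C)C(C)(C)C)C[C@@H](O)CC(=O)OC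
F2 | step 6 | methyl (3R,5S,7S)-3,5,7-tris(tert-butyldimethylsilyloxy)hexadecanoate | CCCCCCCCC[C@H](O[Si](C)(C)C(C)(C)C)C[C@H](O[Si](C)(C)C(C)(C)C)C[C@@H](O[Si](C)(C)C(C)(C)C)CC(=O)OC
F3 | step 6 | methyl (7R,9S,11S)-7,9,11-tris(tert-butyldimethylsilyloxy)-3,5-dioxoicosanoate | CCCCCCCCC[C@H](O[Si](C)(C)C(C)(C)C)C[C@H](O[Si](C)(C)C(C)(C)C)C[C@@H](O[Si](C)(C)C(C)(C)C)CC(=O)CC(=O)CC(=O)OC
F4 | step 6 | 4-hydroxy-6-[(2R,4S,6S)-2,4,6-tris(tert-butyldimethylsilyloxy)pentadecyl]-2H-pyran-2-one | CCCCCCCCC[C@H](O[Si](C)(C)C(C)(C)C)C[C@H](O[Si](C)(C)C(C)(C)C)C[C@@H](O[Si](C)(C)C(C)(C)C)CC1=CC(O)=CC(=O)O1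
F5 | step 8 | methyl (5R,7R,9S)-7,9-bis(tert-butyldimethylsilyloxy)-5-hydroxy-3-oxooctadecanoate | CCCCCCCCC[C@H](O[Si](C)(C)C(C)(C)C)C[C@H](O[Si](C)(C)C(C)(C)C)C[C@@H](O)CC(=O)CC(=O)OC
F6 | step 8 | methyl (3R,5S,7R,9S)-7,9-bis(tert-butyldimethylsilyloxy)-3,5-dihydroxyoctadecanoate | CCCCCCCCC[C@H](O[Si](C)(C)C(C)(C)C)C[C@H](O[Si](C)(C)C(C)(C)C)C[C@@H](O)C[C@@H](O)CC(=O)OC
F7 | step 8 | methyl 2-[(4R,6S)-6-[(2R,4S)-2,4-bis(tert-butyldimethylsilyloxy)tridecyl]-2,2-dimethyl-1,3-dioxan-4-yl]acetate | CCCCCCCCC[C@H](O[Si](C)(C)C(C)(C)C)C[C@H](O[Si](C)(C)C(C)(C)C)C[C@@H]1C[C@H](CC(=O)OC)OC(C)(C)O1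
F8 | step 8 | tert-butyl 4-[(4R,6S)-6-[(2R,4S)-2,4-bis(tert-butyldimethylsilyloxy)tridecyl]-2,2-dimethyl-1,3-dioxan-4-yl]-3-oxobutanoate | CCCCCCCCC[C@H](O[Si](C)(C)C(C)(C)C)C[C@H](O[Si](C)(C)C(C)(C)C)C[C@@H]1C[C@H](CC(=O)CC(=O)OC(C)(C)C)OC(C)(C)O1
F9 | step 8 | tert-butyl (5R,7R,9S,11S)-5,7,9,11-tetrahydroxy-3-oxoicosanoate | CCCCCCCCC[C@H](O)C[C@H](O)C[C@@H](O)C[C@@H](O)CC(=O)CC(=O)OC(C)(C)C
F10 | step 5 | (3R,5S)-3,5-bis(tert-butyldimethylsilyloxy)tetradecan-1-ol | CCCCCCCCC[C@H](O[Si](C)(C)C(C)(C)C)C[C@H](O[Si](C)(C)C(C)(C)C)CCO
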